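All runs are calculated on assumed constants, noise included.

On Monday and on Wednesday product and substrate together made about the whole charge while product sagged slowly, so I treated each reading as a balance rather than a yield.

| flask | substrate | partner | protic impurity | remark | time |
|---|---|---|---|---|---|
| Monday's | 0.40 M (in portions, 4) | 2 M | 0.040 M | run made earlier; portions every 4.0 min |  |
| Wednesday's | 0.60 M (in portions, 4) | 2 M | 0.040 M | run made earlier; portions every 4.0 min |  |
| flask | 0.80 M (in portions, 4) | 2.00 M | 0.0400 M | the portions of substrate follow each other after 4.0 min, the first at the start | 20 h |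

- Monday's (time / h: product / %, substrate / %): 6.00: 46, 57; 12.0: 40, 60; 20.0: 36, 63; 25.0: 31, 69
- Wednesday's (time / h: product / %, substrate / %): 2.00: 46, 55; 4.00: 45, 56; 10.0: 42, 59; 25.0: 32, 69

(standard deviation of a reading: 1.5 percentage points)



- amount of product in percent of the substrate charged, at 2.0 h, 6.0 h, 12 h and 20 h

From Wednesday's reading at 2.00 h I kept 0.497 L mol⁻¹ as Q, the ratio r of product to substrate divided by free partner B, taking B as the charge less the protic impurity and the product (thermodynamic control, in the usual term). But at 25.0 h Wednesday's r was lower, and the same Q then put B at 0.934 M, so I read a decay constant λ of 0.0256 h⁻¹ for free partner.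

The flask's B depends on the product it forms, so I iterated, with product share y = r/(1+r) and r = QB. B before any product gave 49.3%; taking that product out of B gave 43.7%; once more gave 44.4%, my value at 2.0 h. With 0.800 as r there, λ then gave 41.9% at 6.0 h, 38.2% at 12 h and 33.5% at 20 h.

The forecast, reading the decline as “close to zero order”, said 46%, 44.5%, 42% and 38.5%, ending higher than my figure.

The flask gave 43.8%, 41.6%, 38.2% and 33.9%.

    substrate + partner ⇌ product (K = 0.510 L mol⁻¹, k = 2.20 × 10⁻⁴ L mol⁻¹ s⁻¹)
    partner → decomposed reagent (k = 7.50 × 10⁻⁶ s⁻¹)
    partner + protic impurity → quenched reagent (k = 0.00430 L mol⁻¹ s⁻¹)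

At 20.0 h the flask held substrate 66.1%, product 33.9% and partner 49.9% of its charge, which makes Q 0.515 L mol⁻¹, close to Wednesday's reading. This flask stopped at such a balance because of the way back from product to substrate and partner: without that way back it reached >99.9% instead of 33.9%. The falling partner accounts for part of the product's decline: with partner held at its charge, this flask reached 50.5% instead of 33.9%. Q with B at that charge gives 49.8%.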